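## The problem

The target is a trimer of (−)-epicatechin 3-O-gallate in which C4 of the top unit is bonded to C8 of the middle unit and C4 of the middle unit to C8 of the bottom unit (the terminal unit with a C4 methylene); both interflavan bonds are β, trans to the neighbouring C3 oxygen. There are eight stereocentres: C2 and C3 of each unit (all 2R,3R, 2,3-cis) and C4 of the top and middle units. The four of the middle and bottom units can be bought with epicatechin, and C3 of the middle unit can direct its own C4 when the lower interflavan bond is made. The top unit is the hard part: its C4 is a diarylmethine flanked by two 2,6-dioxygenated rings and has no neighbour to lean on if ring C is built last. The molecule carries 21 phenols that oxidise in air, two interflavan bonds that acids cleave, C2 centres that base epimerises in the free phenols, and three gallate esters that do not survive hydrides or organometallic reagents; all phenols are therefore carried as benzyl ethers, and the esters are made last. The feature that opens the chosen route is in ring C of the top unit: C2 and C3 are adjacent, C2 sits on O1 and C3 on C4, and O1 and C4 are ortho substituents of ring A. A C2=C3 enol ether can therefore be closed by olefin metathesis between an O1-bound 1-arylvinyl group and a C4 vinyl group, and C4 with its large aryl substituent can then direct oxygen to C3 and hydride to C2.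

## Retrosynthesis

**Esters and benzyl ethers.** Target 24 is traced to the perbenzylated trigallate 23 by cutting 21 benzyl–oxygen bonds. 23 is traced to triol 21 and three molecules of acid 22 by cutting the three ester C–O bonds, and 21 to the bis-silyl ether 20. Acylating all three hindered C3 hydroxyls at once at the end is preferred to carrying any gallate through the hydride and organotitanium steps. The forward steps must give exhaustive esterification and a hydrogenolysis that leaves the benzylic interflavan bonds alone.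

**C2–H and C3–O of the top unit.** 20 is traced to flav-2-ene 18 through epoxide 19. This cut removes two stereocentres at once and leaves C4 as the only control element. The net addition of H and OH must be anti: epoxidation anti to the C4 aryl, then hydride at C2 with inversion, gives 2,3-cis, 3,4-trans. Hydroboration would add syn and give the 2,3-trans isomer, so it is not used.

**C2=C3 (key disconnection).** 18 is traced to diene 17 by ring-closing metathesis. Compared with cutting O1–C2 or C4–C4a, this cut makes the ring without touching any benzylic C–O bond and without creating a stereocentre. The precursor is simpler by one ring. The forward step must close the ring without moving the C4 vinyl double bond.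

**Enol ether and ester.** 17 is traced to aryl ester 16 (methylenation of C=O), and 16 to phenol 14 and acid 15. This brings in ring B and C2 of the top unit as a stable, commercial acid. The forward step must methylenate a hindered aryl ester in the presence of a terminal alkene.

**C4–C4a of the top unit.** Phenol 14 is traced to its methoxymethyl ether 13, and 13 to dimer allylic phosphate 8 and arene 10 by an SN2′ allylic arylation. Cutting here, not at C4–C8, puts the cheap ring A piece in the role of the organometallic reagent, so it can be used in excess on the valuable dimer. The methoxymethoxy group, the stronger director, steers the metalation to a carbon between itself and a benzyloxy group (10 gives 11, then 12). The forward step must be γ-selective and the ligand must control the face.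

**C8–alkenyl bond.** 8 is traced to allylic alcohol 7, and 7 to bromo dimer 6 by a Stille coupling. The bromine serves first as a cap on C8 and then as the coupling handle.

**Lower interflavan bond.** 6 is traced to the C4-activated 8-bromide 5 and the nucleophile 3, the natural polarity (C4 cation, C8 arene). 5 comes from 4, 4 from 3, 3 from 2 and 2 from epicatechin 1. Silyl ether 3 serves twice, as nucleophile and as precursor of the electrophile. Arene 10 comes from phenol 9.

## Roads not taken

**Alternative 1:** Ring A of the middle unit would be built by benzannulation. The cut removes C8–C8a, C4a–C8a and C6–C7 of that ring. In the forward step, 3-benzyloxycyclobutenone A2 opens on heating and adds the ynol silyl ether A1, an epicatechin-derived top unit carrying the alkyne on C4. Electrocyclisation then gives phenol A3. The merits are real. The top unit comes intact from epicatechin, so its C4 is set by C3 and not by a catalyst. The 4→8 connectivity is fixed by the carbon skeleton. The conditions are neutral. On the top C4 this road is better than the chosen plan, which has to rely on a ligand in step 9. Its weakness is what A3 still lacks: ring C of the middle unit with three stereocentres, its ring B, the whole bottom unit and the second interflavan bond. Only one of the three units would come from epicatechin. The chosen plan keeps two epicatechin units intact, makes the lower interflavan bond by the established cation–arene route and builds only one ring C.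

**Alternative 2:** The cut is O1–C2 of the top unit. The phenol of epoxy phenol A4 opens its cis-2,3-epoxide at the benzylic carbon with inversion under pyridinium p-toluenesulfonate and gives A5, the trimer with a free top C3 hydroxyl. This closure is stereospecific, and A5 already carries the gallates on the middle and bottom units. The endgame would be one esterification and hydrogenolysis, one step fewer than from 20. In both respects it is as good as or better than the chosen plan. Its weak points are these:
- The epoxide carbon bears a 3,4-dibenzyloxyphenyl group, so ionisation before attack is likely and would erode the inversion toward the 2,3-trans isomer.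
- A4 needs a cis-epoxide of defined absolute configuration next to C4, which means a Z-alkene and a reagent-controlled epoxidation on top of the C4 problem, which remains the same as in step 9.
- The two gallates must survive every step used to build A4.

The chosen plan derives C2 and C3 from C4 on a rigid ring in one operation and exposes no acid to an electron-rich benzylic epoxide.

**Alternative 3:** The cut is C4–C4a of the top unit. Carbinol A6 is ionised at C4 with Zn(OTf)2. The ortho carbon of its 3,5-dibenzyloxyphenyl ether attacks, and the C3 gallate steers the 3,4-trans outcome by participation, giving A7. This uses the polarity that flavan chemistry favours and avoids the crowded organometallic coupling. The nucleophilic ring is symmetric, so there is no regiochemical issue, and the top gallate is in place early. For making the C4–aryl bond it is at least as well founded as step 9. Against it: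
- The Lewis acid meets an existing interflavan bond and a C2 benzylic aryl ether that can itself ionise and epimerise.
- A6 needs C2 and C3 set separately in an open chain and is long to make.
- The gallate again restricts the reagents.

The chosen plan sets against this that ring C of the top unit, once closed, meets only neutral or basic reagents, and that C2 becomes a benzylic ether only in the step that fixes its configuration.

Key step: step 13

Assumptions:
- 3,5-Bis(benzyloxy)phenol 9, 3,4-bis(benzyloxy)benzoic acid 15 and 3,4,5-tris(benzyloxy)benzoic acid 22 are bought as such; they are the benzyl ethers of phloroglucinol, 3,4-dihydroxybenzoic acid and gallic acid.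
- The phosphoramidite antipode for step 9 is the one whose sense of induction leads to the R configuration at the new carbon; it is to be fixed on a model cinnamyl phosphate.

## Route

Step 1
Reactants: 1 (−)-epicatechin
Product: 2 5,7,3′,4′-tetra-O-benzyl-(−)-epicatechin
Conditions: BnBr, K2CO3, DMF, 0 °C to rt, argon
Reagents that add atoms: benzyl bromide, BrCc1ccccc1
Why: Williamson etherification; the four phenols are far more acidic than the C3 alcohol, so carbonate alkylates only them, and cold degassed conditions avoid base-induced epimerisation at C2.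

Step 2
Reactants: 2 5,7,3′,4′-tetra-O-benzyl-(−)-epicatechin
Product: 3 3-O-TBS-5,7,3′,4′-tetra-O-benzylepicatechin
Conditions: TBSCl, imidazole, DMF, rt
Reagents that add atoms: tert-butyldimethylsilyl chloride, CC(C)(C)[Si](C)(C)Cl
Why: imidazole-promoted silylation of the only free hydroxyl; the silyl ether survives all steps up to step 15 and its bulk later helps the 4β selectivity.

Step 3
Reactants: 3 3-O-TBS-5,7,3′,4′-tetra-O-benzylepicatechin
Product: 4 8-bromo-3-O-TBS-5,7,3′,4′-tetra-O-benzylepicatechin
Conditions: NBS, CH2Cl2, −78 °C to rt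
Reagents that add atoms: N-bromosuccinimide, O=C1CCC(=O)N1Br
Why: electrophilic aromatic bromination; C8 is the most nucleophilic position of ring A in benzylated flavan-3-ols, so one equivalent of NBS at low temperature should give the 8-bromide.

Step 4
Reactants: 4 8-bromo-3-O-TBS-5,7,3′,4′-tetra-O-benzylepicatechin
Product: 5 8-bromo-4β-(2-ethoxyethoxy)-3-O-TBS-5,7,3′,4′-tetra-O-benzylepicatechin
Conditions: DDQ, 2-ethoxyethanol, CH2Cl2, rt
Reagents that add atoms: 2-ethoxyethanol, CCOCCO
Why: DDQ benzylic oxidation; hydride abstraction at C4 gives a cation stabilised by the 5- and 7-benzyloxy groups, which the alcohol traps anti to the 3-silyloxy group (the C4 configuration is lost again in step 5).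

Step 5
Reactants: 5 8-bromo-4β-(2-ethoxyethoxy)-3-O-TBS-5,7,3′,4′-tetra-O-benzylepicatechin; 3 3-O-TBS-5,7,3′,4′-tetra-O-benzylepicatechin (excess, recovered)
Product: 6 bromo dimer [8-bromo-3-O-TBS-tetra-O-benzylepicatechin]-(4β→8)-[3-O-TBS-tetra-O-benzylepicatechin]
Conditions: TMSOTf (cat.), CH2Cl2, −78 °C
Reagents that add atoms: none
Why: Friedel–Crafts alkylation by a flavan-4-yl cation; C8 of 3 attacks anti to the 3-silyloxy group and sets the middle C4 as 4β (3,4-trans), and the bromine on 5 blocks its own C8 so that self-condensation is suppressed.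

Step 6
Reactants: 6 bromo dimer
Product: 7 dimer allylic alcohol (C8 of the middle unit bears (E)-CH=CH–CH2OH)
Conditions: (E)-Bu3SnCH=CHCH2OH, Pd2(dba)3 (cat.), P(t-Bu)3, CsF, 1,4-dioxane, 80 °C
Reagents that add atoms: (E)-3-(tributylstannyl)prop-2-en-1-ol, CCCC[Sn](CCCC)(CCCC)/C=C/CO
Why: Stille coupling; the bulky electron-rich phosphine allows oxidative addition into the di-ortho-oxygenated aryl bromide, fluoride activates the stannane, and the E geometry is retained.

Step 7
Reactants: 7 dimer allylic alcohol
Product: 8 dimer (E)-allylic diethyl phosphate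
Conditions: ClP(O)(OEt)2, pyridine, DMAP (cat.), CH2Cl2, 0 °C; used without chromatography
Reagents that add atoms: diethyl chlorophosphate, CCOP(=O)(Cl)OCC
Why: phosphorylation of a primary allylic alcohol; the phosphate is stable enough to handle yet a good leaving group for copper, and it is used crude because the electron-rich cinnamyl system ionises easily on silica.

Step 8
Reactants: 9 3,5-bis(benzyloxy)phenol
Product: 10 1,3-bis(benzyloxy)-5-(methoxymethoxy)benzene
Conditions: MOMCl, i-Pr2NEt, CH2Cl2, 0 °C to rt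
Reagents that add atoms: chloromethyl methyl ether, COCCl
Why: acetal protection of the phenol; the methoxymethoxy group is the stronger ortho-directing group on the ring and marks the oxygen that becomes O1 of the top unit.

Step 9
Reactants: 10 1,3-bis(benzyloxy)-5-(methoxymethoxy)benzene (excess); 8 dimer (E)-allylic diethyl phosphate
Product: 13 (R)-1,1-diarylpropene (C8 of the middle unit bears CH(CH=CH2)[2,4-bis(benzyloxy)-6-(methoxymethoxy)phenyl]), via aryllithium 11 (not isolated), via arylmagnesium bromide 12 (not isolated)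
Conditions: n-BuLi, Et2O, 0 °C to rt; MgBr2·OEt2, 0 °C; slow addition to 8, CuBr·SMe2 (cat.), BINOL-derived N,N-bis(1-phenylethyl)phosphoramidite (cat.), CH2Cl2, −78 °C
Reagents that add atoms: none
Why: directed ortho-metalation between the methoxymethoxy and a benzyloxy group (the two such positions are equivalent), transmetalation to magnesium, then copper-catalysed asymmetric SN2′ allylic arylation; the aryl cuprate adds anti to the phosphate at the γ-carbon through a σ-allyl trivalent copper species, and the chiral phosphoramidite selects the alkene face, setting the future top C4.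

Step 10
Reactants: 13 (R)-1,1-diarylpropene
Product: 14 phenol (C8 of the middle unit bears CH(CH=CH2)[2,4-bis(benzyloxy)-6-hydroxyphenyl])
Conditions: TMSOTf, 2,2′-bipyridyl, CH2Cl2, 0 °C; then H2O
Reagents that add atoms: none
Why: buffered silyl triflate cleavage of an aryl methoxymethyl ether through a bipyridinium intermediate and an aryl silyl ether that hydrolyses on work-up; the base keeps the medium non-acidic, so the secondary silyl ethers, the interflavan bond and the allylic stereocentre should survive.

Step 11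
Reactants: 14 phenol; 15 3,4-bis(benzyloxy)benzoic acid
Product: 16 aryl 3,4-bis(benzyloxy)benzoate of 14
Conditions: DCC, DMAP, CH2Cl2, rt
Reagents that add atoms: none
Why: Steglich esterification; the acylpyridinium intermediate acylates the hindered phenol under neutral conditions and brings in ring B and the future C2.

Step 12
Reactants: 16 aryl 3,4-bis(benzyloxy)benzoate
Product: 17 diene (aryl 1-[3,4-bis(benzyloxy)phenyl]vinyl ether bearing the C4 vinyl group)
Conditions: Cp2TiMe2, toluene–THF, 70 °C, dark; filtration through basic alumina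
Reagents that add atoms: dimethyltitanocene, [CH3-].[CH3-].[Ti+4].[cH-]1cccc1.[cH-]1cccc1
Why: Petasis methylenation; Cp2Ti=CH2 formed on heating adds to the ester carbonyl and the oxatitanacyclobutane collapses to the enol ether, a non-basic process that tolerates silyl ethers, benzyl ethers and the terminal alkene.

Step 13
Reactants: 17 diene
Product: 18 protected trimer with the top unit as a 4-aryl-4H-flav-2-ene
Conditions: second-generation Grubbs catalyst RuCl2(H2IMes)(PCy3)(=CHPh) (cat.), 1,4-benzoquinone (cat.), toluene, 70 °C, argon sparge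
Reagents that add atoms: none
Why: Ring-closing olefin metathesis of an enol ether. The ruthenium benzylidene exchanges onto the monosubstituted C4 vinyl group, the more accessible alkene; the new alkylidene adds across the 1,1-disubstituted 1-arylvinyl ether in an intramolecular [2+2] step, and cycloreversion of the ruthenacyclobutane releases ethene and the C2=C3 double bond. The closest known reaction type is the metathesis closure of aryl enol ethers made by titanium methylenation of aryl esters, which gives benzofurans and 4H-chromenes. The ring formed is the six-membered ring C of the top unit, closed by metathesis between two alkenes held ortho to each other on ring A through O1 and C4. No stereocentre is created; the one at C4 must be kept, so 1,4-benzoquinone is added to intercept ruthenium hydrides that would move the vinyl double bond into conjugation with the two aryl groups. The selectivity needed is ring closure over oligomerisation and over unproductive loading at the enol ether; the ortho arrangement, the steric shielding of the 1,1-disubstituted enol ether and the removal of ethene should secure it.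

Step 14
Reactants: 18 protected trimer with the top unit as a 4-aryl-4H-flav-2-ene
Product: 20 protected trimer with a free top C3 hydroxyl (top unit 2,3-cis and 3,4-trans), via flav-2-ene epoxide 19 (not isolated)
Conditions: dimethyldioxirane (acetone), CH2Cl2, −78 to −20 °C; volatiles removed cold; LiBHEt3, THF, −78 to 0 °C
Reagents that add atoms: dimethyldioxirane, CC1(C)OO1
Why: epoxidation of the electron-rich enol ether on the face anti to the pseudo-axial C4 aryl sets the C3 oxygen trans to C4; LiBHEt3 then opens the epoxide at the acetal-type, benzylic C2 with inversion, as in the reduction of glycal epoxides, so that H and OH add anti and the 2R,3R (2,3-cis) array results.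

Step 15
Reactants: 20 protected trimer with a free top C3 hydroxyl
Product: 21 dodeca-O-benzyl procyanidin C1 (triol)
Conditions: TBAF, AcOH, THF, rt to 50 °C
Reagents that add atoms: none
Why: fluoride desilylation of the two secondary silyl ethers; acetic acid buffers the alkoxides so that no base-sensitive centre is disturbed.

Step 16
Reactants: 21 dodeca-O-benzyl procyanidin C1 (triol); 22 3,4,5-tris(benzyloxy)benzoic acid (three molecules are taken up, one per hydroxyl; about 6 equiv charged)
Product: 23 perbenzylated procyanidin C1 3,3′,3″-tri-O-gallate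
Conditions: 22 (6 equiv), DCC (6 equiv), DMAP, CH2Cl2, rt to 40 °C
Reagents that add atoms: 3,4,5-tris(benzyloxy)benzoic acid (the second and third molecules of acid 22 that are built in), O=C(O)c1cc(OCc2ccccc2)c(OCc2ccccc2)c(OCc2ccccc2)c1
Why: threefold Steglich esterification; each of the three C3 hydroxyls takes up one molecule of 22 through its O-acylisourea and the acylpyridinium ion, carbodiimide and DMAP acylation is the established way to galloylate the hindered C3 hydroxyls of benzylated procyanidins, and no stereocentre is involved.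

Step 17
Reactants: 23 perbenzylated procyanidin C1 3,3′,3″-tri-O-gallate
Product: 24 procyanidin C1 3,3′,3″-tri-O-gallate
Conditions: H2 (1 atm), Pd(OH)2 on carbon, THF–MeOH–H2O, rt; filtration and freeze-drying under argon
Reagents that add atoms: none
Why: hydrogenolysis of all 21 benzyl ethers; under one atmosphere over Pd(OH)2 on carbon the esters, the cyclic benzylic ethers and the interflavan bonds of procyanidins are not cleaved.

## Compound list

1 | (−)-epicatechin, (2R,3R) | O[C@@H]1Cc2c(O)cc(O)cc2O[C@@H]1c1ccc(O)c(O)c1 | starting material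

2 | 5,7,3′,4′-tetra-O-benzyl-(−)-epicatechin | O[C@@H]1Cc2c(OCc9ccccc9)cc(OCc9ccccc9)cc2O[C@@H]1c7ccc(OCc9ccccc9)c(OCc9ccccc9)c7 | intermediate

3 | 3-O-(tert-butyldimethylsilyl)-5,7,3′,4′-tetra-O-benzylepicatechin | CC(C)(C)[Si](C)(C)O[C@@H]1Cc2c(OCc9ccccc9)cc(OCc9ccccc9)cc2O[C@@H]1c7ccc(OCc9ccccc9)c(OCc9ccccc9)c7 | intermediate

4 | 8-bromo-3-O-TBS-5,7,3′,4′-tetra-O-benzylepicatechin | CC(C)(C)[Si](C)(C)O[C@@H]1Cc2c(OCc9ccccc9)cc(OCc9ccccc9)c(Br)c2O[C@@H]1c7ccc(OCc9ccccc9)c(OCc9ccccc9)c7 | intermediate

5 | 8-bromo-4β-(2-ethoxyethoxy)-3-O-TBS-5,7,3′,4′-tetra-O-benzylepicatechin (3,4-trans) | CC(C)(C)[Si](C)(C)O[C@@H]1[C@@H](OCCOCC)c2c(OCc9ccccc9)cc(OCc9ccccc9)c(Br)c2O[C@@H]1c7ccc(OCc9ccccc9)c(OCc9ccccc9)c7 | intermediate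

6 | bromo dimer: 8-bromo-3-O-TBS-tetra-O-benzylepicatechin-(4β→8)-3-O-TBS-tetra-O-benzylepicatechin | CC(C)(C)[Si](C)(C)O[C@@H]1[C@@H](c2c(OCc9ccccc9)cc(OCc9ccccc9)c3c2O[C@H](c7ccc(OCc9ccccc9)c(OCc9ccccc9)c7)[C@H](O[Si](C)(C)C(C)(C)C)C3)c2c(OCc9ccccc9)cc(OCc9ccccc9)c(Br)c2O[C@@H]1c7ccc(OCc9ccccc9)c(OCc9ccccc9)c7 | intermediate

7 | dimer allylic alcohol: as 6 with bromine replaced by (E)-3-hydroxyprop-1-enyl | CC(C)(C)[Si](C)(C)O[C@@H]1[C@@H](c2c(OCc9ccccc9)cc(OCc9ccccc9)c3c2O[C@H](c7ccc(OCc9ccccc9)c(OCc9ccccc9)c7)[C@H](O[Si](C)(C)C(C)(C)C)C3)c2c(OCc9ccccc9)cc(OCc9ccccc9)c(/C=C/CO)c2O[C@@H]1c7ccc(OCc9ccccc9)c(OCc9ccccc9)c7 | intermediate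

8 | dimer (E)-allylic diethyl phosphate | CC(C)(C)[Si](C)(C)O[C@@H]1[C@@H](c2c(OCc9ccccc9)cc(OCc9ccccc9)c3c2O[C@H](c7ccc(OCc9ccccc9)c(OCc9ccccc9)c7)[C@H](O[Si](C)(C)C(C)(C)C)C3)c2c(OCc9ccccc9)cc(OCc9ccccc9)c(/C=C/COP(=O)(OCC)OCC)c2O[C@@H]1c7ccc(OCc9ccccc9)c(OCc9ccccc9)c7 | intermediate

9 | 3,5-bis(benzyloxy)phenol | Oc1cc(OCc2ccccc2)cc(OCc2ccccc2)c1 | starting material

10 | 1,3-bis(benzyloxy)-5-(methoxymethoxy)benzene | COCOc1cc(OCc2ccccc2)cc(OCc2ccccc2)c1 | intermediate

11 | 2,4-bis(benzyloxy)-6-(methoxymethoxy)phenyllithium | [Li]c1c(OCOC)cc(OCc2ccccc2)cc1OCc1ccccc1 | intermediate (not isolated)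

12 | 2,4-bis(benzyloxy)-6-(methoxymethoxy)phenylmagnesium bromide | Br[Mg]c1c(OCOC)cc(OCc2ccccc2)cc1OCc1ccccc1 | intermediate (not isolated)

13 | (R)-1,1-diarylpropene: C8 of the middle unit of the dimer bears CH(CH=CH2)[2,4-bis(benzyloxy)-6-(methoxymethoxy)phenyl]; this carbon is the future top C4 | CC(C)(C)[Si](C)(C)O[C@@H]1[C@@H](c2c(OCc9ccccc9)cc(OCc9ccccc9)c3c2O[C@H](c7ccc(OCc9ccccc9)c(OCc9ccccc9)c7)[C@H](O[Si](C)(C)C(C)(C)C)C3)c2c(OCc9ccccc9)cc(OCc9ccccc9)c([C@H](C=C)c4c(OCc9ccccc9)cc(OCc9ccccc9)cc4OCOC)c2O[C@@H]1c7ccc(OCc9ccccc9)c(OCc9ccccc9)c7 | intermediate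

14 | phenol: as 13 with the methoxymethyl ether replaced by OH | CC(C)(C)[Si](C)(C)O[C@@H]1[C@@H](c2c(OCc9ccccc9)cc(OCc9ccccc9)c3c2O[C@H](c7ccc(OCc9ccccc9)c(OCc9ccccc9)c7)[C@H](O[Si](C)(C)C(C)(C)C)C3)c2c(OCc9ccccc9)cc(OCc9ccccc9)c([C@H](C=C)c4c(OCc9ccccc9)cc(OCc9ccccc9)cc4O)c2O[C@@H]1c7ccc(OCc9ccccc9)c(OCc9ccccc9)c7 | intermediate

15 | 3,4-bis(benzyloxy)benzoic acid | O=C(O)c1ccc(OCc2ccccc2)c(OCc2ccccc2)c1 | starting material

16 | aryl ester: 3,4-bis(benzyloxy)benzoate of phenol 14 | CC(C)(C)[Si](C)(C)O[C@@H]1[C@@H](c2c(OCc9ccccc9)cc(OCc9ccccc9)c3c2O[C@H](c7ccc(OCc9ccccc9)c(OCc9ccccc9)c7)[C@H](O[Si](C)(C)C(C)(C)C)C3)c2c(OCc9ccccc9)cc(OCc9ccccc9)c([C@H](C=C)c4c(OCc9ccccc9)cc(OCc9ccccc9)cc4OC(=O)c7ccc(OCc9ccccc9)c(OCc9ccccc9)c7)c2O[C@@H]1c7ccc(OCc9ccccc9)c(OCc9ccccc9)c7 | intermediate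

17 | diene: O1 1-[3,4-bis(benzyloxy)phenyl]vinyl ether with a vinyl group on C4 (key-step precursor) | CC(C)(C)[Si](C)(C)O[C@@H]1[C@@H](c2c(OCc9ccccc9)cc(OCc9ccccc9)c3c2O[C@H](c7ccc(OCc9ccccc9)c(OCc9ccccc9)c7)[C@H](O[Si](C)(C)C(C)(C)C)C3)c2c(OCc9ccccc9)cc(OCc9ccccc9)c([C@H](C=C)c4c(OCc9ccccc9)cc(OCc9ccccc9)cc4OC(=C)c7ccc(OCc9ccccc9)c(OCc9ccccc9)c7)c2O[C@@H]1c7ccc(OCc9ccccc9)c(OCc9ccccc9)c7 | intermediate

18 | protected trimer with the top unit as a (4R)-4-aryl-4H-flav-2-ene (key-step product) | CC(C)(C)[Si](C)(C)O[C@@H]1[C@@H](c2c(OCc9ccccc9)cc(OCc9ccccc9)c3c2O[C@H](c7ccc(OCc9ccccc9)c(OCc9ccccc9)c7)[C@H](O[Si](C)(C)C(C)(C)C)C3)c2c(OCc9ccccc9)cc(OCc9ccccc9)c([C@H]3c4c(OCc9ccccc9)cc(OCc9ccccc9)cc4OC(c7ccc(OCc9ccccc9)c(OCc9ccccc9)c7)=C3)c2O[C@@H]1c7ccc(OCc9ccccc9)c(OCc9ccccc9)c7 | intermediate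

19 | 2,3-epoxide of 18, oxygen on the face opposite the C4 aryl group | CC(C)(C)[Si](C)(C)O[C@@H]1[C@@H](c2c(OCc9ccccc9)cc(OCc9ccccc9)c3c2O[C@H](c7ccc(OCc9ccccc9)c(OCc9ccccc9)c7)[C@H](O[Si](C)(C)C(C)(C)C)C3)c2c(OCc9ccccc9)cc(OCc9ccccc9)c([C@H]3c4c(OCc9ccccc9)cc(OCc9ccccc9)cc4O[C@]5(c7ccc(OCc9ccccc9)c(OCc9ccccc9)c7)O[C@H]35)c2O[C@@H]1c7ccc(OCc9ccccc9)c(OCc9ccccc9)c7 | intermediate (not isolated)

20 | protected trimer: dodeca-O-benzyl procyanidin C1 with TBS ethers on the middle and bottom C3 oxygens and a free top C3 hydroxyl (top unit 2R,3R,4R) | CC(C)(C)[Si](C)(C)O[C@@H]1[C@@H](c2c(OCc9ccccc9)cc(OCc9ccccc9)c3c2O[C@H](c7ccc(OCc9ccccc9)c(OCc9ccccc9)c7)[C@H](O[Si](C)(C)C(C)(C)C)C3)c2c(OCc9ccccc9)cc(OCc9ccccc9)c([C@H]3c4c(OCc9ccccc9)cc(OCc9ccccc9)cc4O[C@H](c7ccc(OCc9ccccc9)c(OCc9ccccc9)c7)[C@@H]3O)c2O[C@@H]1c7ccc(OCc9ccccc9)c(OCc9ccccc9)c7 | intermediate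

21 | dodeca-O-benzyl procyanidin C1 (three free C3 hydroxyls) | O[C@@H]1[C@@H](c2c(OCc9ccccc9)cc(OCc9ccccc9)c3c2O[C@H](c7ccc(OCc9ccccc9)c(OCc9ccccc9)c7)[C@H](O)C3)c2c(OCc9ccccc9)cc(OCc9ccccc9)c([C@H]3c4c(OCc9ccccc9)cc(OCc9ccccc9)cc4O[C@H](c7ccc(OCc9ccccc9)c(OCc9ccccc9)c7)[C@@H]3O)c2O[C@@H]1c7ccc(OCc9ccccc9)c(OCc9ccccc9)c7 | intermediate

22 | 3,4,5-tris(benzyloxy)benzoic acid | O=C(O)c1cc(OCc2ccccc2)c(OCc2ccccc2)c(OCc2ccccc2)c1 | starting material

23 | perbenzylated procyanidin C1 3,3′,3″-tri-O-gallate (21 benzyl ethers) | O=C(c8cc(OCc9ccccc9)c(OCc9ccccc9)c(OCc9ccccc9)c8)O[C@@H]1[C@@H](c2c(OCc9ccccc9)cc(OCc9ccccc9)c3c2O[C@H](c7ccc(OCc9ccccc9)c(OCc9ccccc9)c7)[C@H](OC(=O)c8cc(OCc9ccccc9)c(OCc9ccccc9)c(OCc9ccccc9)c8)C3)c2c(OCc9ccccc9)cc(OCc9ccccc9)c([C@H]3c4c(OCc9ccccc9)cc(OCc9ccccc9)cc4O[C@H](c7ccc(OCc9ccccc9)c(OCc9ccccc9)c7)[C@@H]3OC(=O)c8cc(OCc9ccccc9)c(OCc9ccccc9)c(OCc9ccccc9)c8)c2O[C@@H]1c7ccc(OCc9ccccc9)c(OCc9ccccc9)c7 | intermediate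

24 | procyanidin C1 3,3′,3″-tri-O-gallate | O=C(O[C@@H]1[C@@H](c2c(O)cc(O)c3c2O[C@H](c2ccc(O)c(O)c2)[C@H](OC(=O)c2cc(O)c(O)c(O)c2)C3)c2c(O)cc(O)c([C@H]3c4c(O)cc(O)cc4O[C@H](c4ccc(O)c(O)c4)[C@@H]3OC(=O)c3cc(O)c(O)c(O)c3)c2O[C@@H]1c1ccc(O)c(O)c1)c1cc(O)c(O)c(O)c1 | target

## Step count and least certain steps

Total: 17 steps. Longest linear sequence: 16 steps (steps 1–7 and 9–17, from 1 to 24).

**Step 9 (allylic arylation).**
- Most likely failure: substitution at the α-carbon or no substitution at all, because both partners are di-ortho-oxygenated and the γ-carbon is benzylic and crowded.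
- Also possible: ionisation of the electron-rich allylic phosphate before copper reaches it, and poor facial selectivity if ligand and substrate are mismatched.
- Fallback: it sets out from 7 and 9 and comes back at 14. A Mitsunobu etherification (PPh3, DIAD, THF) should give the aryl cinnamyl ether F1. Heating F1 in N,N-diethylaniline at about 180 °C should bring about the aromatic Claisen rearrangement, which forms the same C4–C4a bond intramolecularly at the γ-carbon and leaves the phenol free.
- The two ortho positions of the 3,5-dibenzyloxyphenyl ring are equivalent, so one regioisomer results. Steps 8 and 10 fall away.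
- The price is that C4 is then set by the substrate alone, and the epimers would have to be separated at 14.

**Step 13 (key step).**
- Most likely failure: slow initiation at the vinyl group next to the diarylmethine, followed by catalyst decay to hydrides that move the double bond into conjugation and erase C4.
- Also possible: hydrolysis of the acid-sensitive enol ether on handling.
- Fallback: it sets out from 16 and comes back at 18. A reduced titanium ethylidene reagent (TiCl4, Zn, PbCl2 (cat.), CH3CHBr2, TMEDA, THF) converts olefinic esters directly into cyclic enol ethers by carbonyl–olefin metathesis. This skips the isolation of 17 and uses no ruthenium; no new isolable compound arises.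

**Step 14 (epoxidation and hydride opening).**
- Most likely failure: ionisation of the epoxide at C2 before hydride arrives, with loss of the inversion, hydride shift to a flavan-3-one, or delivery of hydride from the alkoxide side.
- Also possible: oxidation at the C4–H bond by excess dioxirane.
- Fallback: it sets out from 18 and comes back at 20. Epoxidation in CH2Cl2–methanol should give the 2-methoxy ketal F2. Ionic reduction (Et3SiH, BF3·OEt2, CH2Cl2, −78 °C) passes through the cyclic oxocarbenium ion, in which the C3 oxygen is pseudo-axial; axial delivery of hydride anti to it is the known way to 2,3-cis-flavans by reductive etherification.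

**Step 6 (Stille coupling).**
- Most likely failure: slow oxidative addition at the di-ortho-oxygenated, electron-rich aryl bromide, with protodebromination and loss of the stannane taking over.
- Fallback: it sets out from 6 and comes back at 7. Bromine–lithium exchange (t-BuLi, THF, −78 °C) and DMF should give the aldehyde F3. A Horner–Wadsworth–Emmons reaction (triethyl phosphonoacetate, NaH, THF) should give the (E)-enoate F4, and reduction with i-Bu2AlH (CH2Cl2, −78 °C) should give 7. This costs two more steps.

## Further compounds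

F1 | step 9 | aryl cinnamyl ether: C8 of the middle unit of the dimer bears (E)-CH=CH–CH2–O–[3,5-bis(benzyloxy)phenyl] | CC(C)(C)[Si](C)(C)O[C@@H]1[C@@H](c2c(OCc9ccccc9)cc(OCc9ccccc9)c3c2O[C@H](c7ccc(OCc9ccccc9)c(OCc9ccccc9)c7)[C@H](O[Si](C)(C)C(C)(C)C)C3)c2c(OCc9ccccc9)cc(OCc9ccccc9)c(/C=C/COc4cc(OCc9ccccc9)cc(OCc9ccccc9)c4)c2O[C@@H]1c7ccc(OCc9ccccc9)c(OCc9ccccc9)c7

F0 | step 13 | none | none

F2 | step 14 | 2-methoxy ketal: as 20 with a methoxy group on the top C2, trans to the C3 hydroxyl | CC(C)(C)[Si](C)(C)O[C@@H]1[C@@H](c2c(OCc9ccccc9)cc(OCc9ccccc9)c3c2O[C@H](c7ccc(OCc9ccccc9)c(OCc9ccccc9)c7)[C@H](O[Si](C)(C)C(C)(C)C)C3)c2c(OCc9ccccc9)cc(OCc9ccccc9)c([C@H]3c4c(OCc9ccccc9)cc(OCc9ccccc9)cc4O[C@](OC)(c7ccc(OCc9ccccc9)c(OCc9ccccc9)c7)[C@@H]3O)c2O[C@@H]1c7ccc(OCc9ccccc9)c(OCc9ccccc9)c7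

F3 | step 6 | dimer 8-carbaldehyde: as 6 with bromine replaced by CHO | CC(C)(C)[Si](C)(C)O[C@@H]1[C@@H](c2c(OCc9ccccc9)cc(OCc9ccccc9)c3c2O[C@H](c7ccc(OCc9ccccc9)c(OCc9ccccc9)c7)[C@H](O[Si](C)(C)C(C)(C)C)C3)c2c(OCc9ccccc9)cc(OCc9ccccc9)c(C=O)c2O[C@@H]1c7ccc(OCc9ccccc9)c(OCc9ccccc9)c7

F4 | step 6 | dimer ethyl (E)-propenoate: as 6 with bromine replaced by (E)-CH=CH–CO2Et | CC(C)(C)[Si](C)(C)O[C@@H]1[C@@H](c2c(OCc9ccccc9)cc(OCc9ccccc9)c3c2O[C@H](c7ccc(OCc9ccccc9)c(OCc9ccccc9)c7)[C@H](O[Si](C)(C)C(C)(C)C)C3)c2c(OCc9ccccc9)cc(OCc9ccccc9)c(/C=C/C(=O)OCC)c2O[C@@H]1c7ccc(OCc9ccccc9)c(OCc9ccccc9)c7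

A1 | alternative 1 | ynol silyl ether: 3-O-TBS-5,7,3′,4′-tetra-O-benzylepicatechin carrying a 4β-[(triisopropylsilyloxy)ethynyl] group | CC(C)[Si](C(C)C)(C(C)C)OC#C[C@H]3c4c(OCc9ccccc9)cc(OCc9ccccc9)cc4O[C@H](c7ccc(OCc9ccccc9)c(OCc9ccccc9)c7)[C@@H]3O[Si](C)(C)C(C)(C)C

A2 | alternative 1 | 3-(benzyloxy)cyclobut-2-en-1-one | O=C1C=C(OCc2ccccc2)C1

A3 | alternative 1 | top unit carrying the new middle ring A as a 2-substituted 5-benzyloxy-3-(triisopropylsilyloxy)phenol | Oc1cc(OCc9ccccc9)cc(O[Si](C(C)C)(C(C)C)C(C)C)c1[C@H]3c4c(OCc9ccccc9)cc(OCc9ccccc9)cc4O[C@H](c7ccc(OCc9ccccc9)c(OCc9ccccc9)c7)[C@@H]3O[Si](C)(C)C(C)(C)C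

A4 | alternative 2 | epoxy phenol: dimer digallate whose middle C8 bears CH[2,4-bis(benzyloxy)-6-hydroxyphenyl] attached to a cis-2-aryl epoxide | O=C(c8cc(OCc9ccccc9)c(OCc9ccccc9)c(OCc9ccccc9)c8)O[C@@H]1[C@@H](c2c(OCc9ccccc9)cc(OCc9ccccc9)c3c2O[C@H](c7ccc(OCc9ccccc9)c(OCc9ccccc9)c7)[C@H](OC(=O)c8cc(OCc9ccccc9)c(OCc9ccccc9)c(OCc9ccccc9)c8)C3)c2c(OCc9ccccc9)cc(OCc9ccccc9)c([C@@H](c4c(OCc9ccccc9)cc(OCc9ccccc9)cc4O)[C@H]5O[C@H]5c7ccc(OCc9ccccc9)c(OCc9ccccc9)c7)c2O[C@@H]1c7ccc(OCc9ccccc9)c(OCc9ccccc9)c7

A5 | alternative 2 | perbenzylated trimer with a free top C3 hydroxyl and gallates on the middle and bottom units | O=C(c8cc(OCc9ccccc9)c(OCc9ccccc9)c(OCc9ccccc9)c8)O[C@@H]1[C@@H](c2c(OCc9ccccc9)cc(OCc9ccccc9)c3c2O[C@H](c7ccc(OCc9ccccc9)c(OCc9ccccc9)c7)[C@H](OC(=O)c8cc(OCc9ccccc9)c(OCc9ccccc9)c(OCc9ccccc9)c8)C3)c2c(OCc9ccccc9)cc(OCc9ccccc9)c([C@H]3c4c(OCc9ccccc9)cc(OCc9ccccc9)cc4O[C@H](c7ccc(OCc9ccccc9)c(OCc9ccccc9)c7)[C@@H]3O)c2O[C@@H]1c7ccc(OCc9ccccc9)c(OCc9ccccc9)c7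

A6 | alternative 3 | C4 carbinol: bis-TBS dimer whose middle C8 bears CH(OH)–CH(O-galloyl)–CH(aryl)–O–[3,5-bis(benzyloxy)phenyl]; carbinol configuration open because it is lost on ionisation | CC(C)(C)[Si](C)(C)O[C@@H]1[C@@H](c2c(OCc9ccccc9)cc(OCc9ccccc9)c3c2O[C@H](c7ccc(OCc9ccccc9)c(OCc9ccccc9)c7)[C@H](O[Si](C)(C)C(C)(C)C)C3)c2c(OCc9ccccc9)cc(OCc9ccccc9)c(C(O)[C@@H](OC(=O)c8cc(OCc9ccccc9)c(OCc9ccccc9)c(OCc9ccccc9)c8)[C@@H](c7ccc(OCc9ccccc9)c(OCc9ccccc9)c7)Oc4cc(OCc9ccccc9)cc(OCc9ccccc9)c4)c2O[C@@H]1c7ccc(OCc9ccccc9)c(OCc9ccccc9)c7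

A7 | alternative 3 | perbenzylated trimer with the top gallate in place and TBS ethers on the middle and bottom units | CC(C)(C)[Si](C)(C)O[C@@H]1[C@@H](c2c(OCc9ccccc9)cc(OCc9ccccc9)c3c2O[C@H](c7ccc(OCc9ccccc9)c(OCc9ccccc9)c7)[C@H](O[Si](C)(C)C(C)(C)C)C3)c2c(OCc9ccccc9)cc(OCc9ccccc9)c([C@H]3c4c(OCc9ccccc9)cc(OCc9ccccc9)cc4O[C@H](c7ccc(OCc9ccccc9)c(OCc9ccccc9)c7)[C@@H]3OC(=O)c8cc(OCc9ccccc9)c(OCc9ccccc9)c(OCc9ccccc9)c8)c2O[C@@H]1c7ccc(OCc9ccccc9)c(OCc9ccccc9)c7
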